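Counting partner is the easy step, so we start there for whoever takes over the flasks south, north and east.

| flask | substrate | partner | scavenger | remark | time |
|---|---|---|---|---|---|
| Friday's | 1.6 M | 1.6 M | 0.53 M | run made earlier |  |
| south | 1.6 M | 1.60 M | 0.800 M |  | 3.0 h |
| north | 1.6 M | 1.60 M | 1.20 M |  | 3.0 h |
| east | 1.6 M | 1.60 M | 1.80 M |  | 3.0 h |

- Friday's (time / min: substrate / %, first product / %): 30.0: 57.3, 35.3; 60.0: 50.3, 38.0; 90.0: 48.1, 40.8; 120: 46.3, 40.6

(scatter of a reading: 0.5 percentage points)

- for released group the idle adduct is counted in
- steps thought possible: partner + first product -> double product + released group; partner + released group <-> idle adduct; partner -> decomposed reagent; scavenger + released group -> scavenged by-product; substrate + partner -> first product + released group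
- no earlier run changes the charge of scavenger; that part of a forecast is a guess

* part of the substrate that has reacted at the end, south
* part of the substrate that has reacted at the end, north
* part of the substrate that has reacted at the end, east
* what raising the concentration of scavenger from its lowest to its highest value here does to the part of the substrate that has reacted (changes below 5 percentage points count as none) (it rises / no change / it falls)

Each first product cost one partner and each double product two, and Friday's last reading leaves 13.1% of the substrate as double product, so 66.8% of the charged partner entered products. Following one partner molecule, we define the fork ratio ρ, a selectivity factor, as charged partner in products per charged partner outside them, here as read at that last reading: ρ = 2.01. Friday's substrate fell by 1.8 percentage points between its last two readings, so we read that run as close to its stopping point.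

No earlier run moves the scavenger, so our reckoning rests on a guess: partner is lost without any help from the scavenger, and, with the partner charge held, ρ grows in proportion to the substrate charge. South, north and east then share Friday's ρ and its split between the two products, and we expect them to stop near 53.7% reacted, so the taker-over should expect that at 3.0 h and leave the scavenger dose untouched.

The forecast differs, holding that beyond the scavenger charge “each further released group ties up one partner as idle adduct”: it gives 59% for south, 66% for north and 70.5% for east, so that it rises.

The flasks give 54.3% for south, 54.4% for north and 54.4% for east, a shift of 0.11 points, which counts as no change.

    partner + first product → double product + released group (k = 2.50 × 10⁻⁴ M⁻¹ s⁻¹)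
    partner + released group ⇌ idle adduct, settled at all times (K = 2.10 M⁻¹)
    partner → decomposed reagent (k = 2.50 × 10⁻⁴ s⁻¹)
    scavenger + released group → scavenged by-product (k = 0.130 M⁻¹ s⁻¹)
    substrate + partner → first product + released group (k = 3.80 × 10⁻⁴ M⁻¹ s⁻¹)

For east, ρ reckons 0.531 M of decomposed reagent, and east holds 0.516 M at 3.00 h, with free partner, the limiting reagent, down to 0.046% of its charge. Scaled to a neighbour of east charged with 0.96 M of substrate, ρ becomes 1.21 and reckons 0.725 M of decomposed reagent, and that neighbour holds 0.732 M at 3.00 h.

The data come from a simulation with constants of no real substance.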